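**Retrosynthetic overview**
1. Feature: the C3 methoxy group sits on C2=C3 of the furan ring. This enol-ether bond (O1–C2=C3) is conjugated to rings A and B and is the easiest π bond of the molecule to oxidise. C2 carries ring B and no hydrogen, so a 2,3-dimethoxy adduct can re-aromatise only by losing the C2 methoxy group and H3.
2. C3–O: target ⇐ 2,3-dimethoxy-2,3-dihydrobenzofuran (acid: loss of methanol, MOM removal) ⇐ bis-MOM 5-prenyl-2-arylbenzofuran plus two methanol (anodic oxidation).
3. C5–CH2 (prenyl): C5 aryllithium from the 5-bromobenzofuran plus prenyl bromide, placed after all iodination and palladium chemistry.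
4. Furan ring (the only ring made; rings A and B are bought): C3a–C3 by Sonogashira coupling at the C–I bond of 4-bromo-6-iodoresorcinol with the ring B alkyne from isovanillin, then O1–C2 by 5-endo-dig closure.

Key step: step 7

Remark: the target has no stereocentre. The two stereocentres created in step 7 are formed without control and are erased in step 8, so no stereocontrol is planned.

**Step 1**
Reactants: 1 isovanillin (3-hydroxy-4-methoxybenzaldehyde)
Product: 2 4-methoxy-3-(methoxymethoxy)benzaldehyde
Conditions: MOMCl (1.3 equiv), K2CO3 (2 equiv), acetone, 0 °C → rt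
Reagents that add atoms: chloromethyl methyl ether (MOMCl), COCCl
Why: Williamson-type O-alkylation of the only phenol with the reactive α-chloro ether should be clean, and the MOM acetal tolerates the basic, organometallic and buffered anodic steps that follow.

**Step 2**
Reactants: 2 4-methoxy-3-(methoxymethoxy)benzaldehyde
Product: 3 4-ethynyl-1-methoxy-2-(methoxymethoxy)benzene
Conditions: Ohira–Bestmann reagent (1.3 equiv), K2CO3 (2 equiv), MeOH, rt
Reagents that add atoms: dimethyl (1-diazo-2-oxopropyl)phosphonate (Ohira–Bestmann reagent), CC(=O)C(=[N+]=[N-])P(=O)(OC)OC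
Why: Seyferth–Gilbert homologation in the Ohira–Bestmann variant turns non-enolisable aryl aldehydes into terminal alkynes under mild carbonate/methanol conditions that leave the MOM acetal untouched.

**Step 3**
Reactants: 4 4-bromoresorcinol (4-bromobenzene-1,3-diol)
Product: 5 4-bromo-6-iodobenzene-1,3-diol
Conditions: NIS (1.0 equiv), MeCN, 0 °C → rt, dark
Reagents that add atoms: N-iodosuccinimide, O=C1CCC(=O)N1I
Why: Electrophilic aromatic iodination should go to C6, ortho to one hydroxyl and para to the other, because C2 is crowded between both hydroxyls and C5 is meta to both, which is the same preference that gives 4,6-dihalides from resorcinol under non-basic conditions.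

**Step 4**
Reactants: 5 4-bromo-6-iodobenzene-1,3-diol; 3 4-ethynyl-1-methoxy-2-(methoxymethoxy)benzene
Product: 7 5-bromo-2-[4-methoxy-3-(methoxymethoxy)phenyl]-1-benzofuran-6-ol, via 2-alkynylphenol 6 (not isolated)
Conditions: PdCl2(PPh3)2 (3 mol %), CuI (5 mol %), Et3N (4 equiv), degassed DMF, rt → 70 °C
Reagents that add atoms: none
Why: Sonogashira coupling occurs at C–I because oxidative addition of zerovalent palladium to the electron-rich C–Br bond is much slower at this temperature, and the ortho hydroxyl then adds to the metal-activated alkyne by 5-endo-dig hydroalkoxylation to form O1–C2, the other hydroxyl being para to the alkyne and out of reach.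

**Step 5**
Reactants: 7 5-bromo-2-[4-methoxy-3-(methoxymethoxy)phenyl]-1-benzofuran-6-ol
Product: 8 5-bromo-2-[4-methoxy-3-(methoxymethoxy)phenyl]-6-(methoxymethoxy)-1-benzofuran
Conditions: MOMCl (1.5 equiv), K2CO3 (2.5 equiv), acetone, rt → 40 °C
Reagents that add atoms: chloromethyl methyl ether (MOMCl), COCCl
Why: Williamson-type O-alkylation masks the last free phenol, which would otherwise quench the aryllithium of step 6 and be oxidised itself in step 7.

**Step 6**
Reactants: 8 5-bromo-2-[4-methoxy-3-(methoxymethoxy)phenyl]-6-(methoxymethoxy)-1-benzofuran; 9 prenyl bromide (1-bromo-3-methylbut-2-ene)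
Product: 11 2-[4-methoxy-3-(methoxymethoxy)phenyl]-6-(methoxymethoxy)-5-(3-methylbut-2-en-1-yl)-1-benzofuran, via C5 aryllithium 10 (not isolated)
Conditions: n-BuLi (1.05 equiv), THF, −78 °C, 15 min; CuBr·SMe2 (0.2 equiv); 9 (1.5 equiv), −78 → 0 °C
Reagents that add atoms: prenyl bromide (9), CC(C)=CCBr
Why: Bromine–lithium exchange outruns any deprotonation at −78 °C and gives an aryllithium held by the neighbouring MOM oxygen, which prenyl bromide alkylates at its unhindered primary carbon (copper-assisted SN2), a standard prenylation of MOM-protected phenols.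

**Step 7**
Reactants: 11 2-[4-methoxy-3-(methoxymethoxy)phenyl]-6-(methoxymethoxy)-5-(3-methylbut-2-en-1-yl)-1-benzofuran; 12 methanol (reactant and solvent)
Product: 13 2,3-dimethoxy-2-[4-methoxy-3-(methoxymethoxy)phenyl]-6-(methoxymethoxy)-5-(3-methylbut-2-en-1-yl)-2,3-dihydro-1-benzofuran (racemic, cis/trans mixture at C2/C3)
Conditions: undivided cell, graphite anode, Pt cathode, Et4NOTs (0.1 M), 2,6-lutidine (3 equiv), MeOH/THF 3:1, 0 °C, anode potential held at the foot of the first oxidation wave (located by cyclic voltammetry), stopped at 2.0–2.2 F/mol; NaHCO3 work-up, Et3N-deactivated silica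
Reagents that add atoms: methanol (12), CO
Why: Anodic 2,3-dimethoxylation of a benzofuran by an electron transfer/addition/electron transfer/addition sequence: the donor-substituted 2-arylbenzofuran π system loses one electron at graphite, methanol adds to the radical cation at C3, the C2 radical flanked by O1 and ring B is oxidised to an oxocarbenium ion, a second methanol caps it as the mixed ketal, and protons are reduced to hydrogen at the cathode. The closest known reactions are the anodic dimethoxylations of benzofuran itself, of simple enol ethers and of dimethoxystilbenes in methanol. No ring is closed; C2 and C3 become stereocentres with no controlling element, so a mixture of diastereomers is expected, and both centres vanish in step 8. The chemoselectivity needed is oxidation of the tetra-oxygenated stilbene-like chromophore in preference to the isolated trisubstituted prenyl alkene and to the two separated arenes of 13, all of which should oxidise at clearly higher potential, so potential control and the charge limit secure it. 2,6-Lutidine keeps the anode layer from turning acidic, so the C2 ketal cannot lose methanol during the run, which matters because the resulting 3-methoxybenzofuran would be oxidised more easily than 11. The site of the first methanol attack does not matter, since attack at C2 leads through a C3 cation stabilised by the para C6 oxygen to the same adduct.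

**Step 8**
Reactants: 13 2,3-dimethoxy-2-[4-methoxy-3-(methoxymethoxy)phenyl]-6-(methoxymethoxy)-5-(3-methylbut-2-en-1-yl)-2,3-dihydro-1-benzofuran
Product: 15 2-(3-hydroxy-4-methoxyphenyl)-3-methoxy-5-(3-methylbut-2-en-1-yl)-1-benzofuran-6-ol (target), via bis-MOM 3-methoxybenzofuran 14 (not isolated)
Conditions: anhydrous HCl (ca. 0.5 M) in MeOH, 0 → 40 °C; NaHCO3 quench
Reagents that add atoms: none
Why: Acid ionises the C2 mixed ketal to an oxocarbenium ion stabilised by O1 and ring B, loss of H3 (E1) restores the aromatic furan with the methoxy group left on C3 from either diastereomer, and the same acid passes both MOM groups to methanol by transacetalisation under conditions of the kind routinely used on ortho-prenylphenol MOM ethers.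

**Compound list**
1 | isovanillin (3-hydroxy-4-methoxybenzaldehyde) | COc1ccc(C=O)cc1O | starting material
2 | 4-methoxy-3-(methoxymethoxy)benzaldehyde | COCOc1cc(C=O)ccc1OC | intermediate
3 | 4-ethynyl-1-methoxy-2-(methoxymethoxy)benzene | COCOc1cc(C#C)ccc1OC | intermediate
4 | 4-bromoresorcinol (4-bromobenzene-1,3-diol) | Oc1ccc(Br)c(O)c1 | starting material
5 | 4-bromo-6-iodobenzene-1,3-diol | Oc1cc(O)c(I)cc1Br | intermediate
6 | 4-bromo-6-{[4-methoxy-3-(methoxymethoxy)phenyl]ethynyl}benzene-1,3-diol (not isolated) | COCOc1cc(C#Cc2cc(Br)c(O)cc2O)ccc1OC | intermediate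
7 | 5-bromo-2-[4-methoxy-3-(methoxymethoxy)phenyl]-1-benzofuran-6-ol | COCOc1cc(-c2cc3cc(Br)c(O)cc3o2)ccc1OC | intermediate
8 | 5-bromo-2-[4-methoxy-3-(methoxymethoxy)phenyl]-6-(methoxymethoxy)-1-benzofuran | COCOc1cc(-c2cc3cc(Br)c(OCOC)cc3o2)ccc1OC | intermediate
9 | prenyl bromide (1-bromo-3-methylbut-2-ene) | CC(C)=CCBr | starting material
10 | {2-[4-methoxy-3-(methoxymethoxy)phenyl]-6-(methoxymethoxy)-1-benzofuran-5-yl}lithium (not isolated) | COCOc1cc(-c2cc3cc([Li])c(OCOC)cc3o2)ccc1OC | intermediate
11 | 2-[4-methoxy-3-(methoxymethoxy)phenyl]-6-(methoxymethoxy)-5-(3-methylbut-2-en-1-yl)-1-benzofuran | COCOc1cc2oc(-c3ccc(OC)c(OCOC)c3)cc2cc1CC=C(C)C | intermediate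
12 | methanol | CO | starting material
13 | 2,3-dimethoxy-2-[4-methoxy-3-(methoxymethoxy)phenyl]-6-(methoxymethoxy)-5-(3-methylbut-2-en-1-yl)-2,3-dihydro-1-benzofuran (racemic mixture of C2/C3 diastereomers, configuration undefined) | COCOc1cc2OC(OC)(c3ccc(OC)c(OCOC)c3)C(OC)c2cc1CC=C(C)C | intermediate
14 | 3-methoxy-2-[4-methoxy-3-(methoxymethoxy)phenyl]-6-(methoxymethoxy)-5-(3-methylbut-2-en-1-yl)-1-benzofuran (not isolated) | COCOc1cc2oc(-c3ccc(OC)c(OCOC)c3)c(OC)c2cc1CC=C(C)C | intermediate
15 | 2-(3-hydroxy-4-methoxyphenyl)-3-methoxy-5-(3-methylbut-2-en-1-yl)-1-benzofuran-6-ol | COc1ccc(-c2oc3cc(O)c(CC=C(C)C)cc3c2OC)cc1O | target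

**Total step count:** 8. **Longest linear sequence:** 7 (steps 1, 2, 4, 5, 6, 7, 8 from isovanillin).

**Steps most likely to fail**

Step 7.
- What may go wrong:
  - The radical cation may lose a proton from the benzylic/allylic CH2 of the prenyl group, which leads to side-chain methoxylation.
  - The ketal may lose methanol at the anode, and the resulting enol ether would then be over-oxidised.
  - The radical cation may dimerise, or the electrode may foul.
- Fallback (chemical oxygen transfer before the alkene is present), from 8 back to 14:
  - Bromide 8 carries no prenyl group. It is treated with dimethyldioxirane in acetone/CH2Cl2/MeOH at −40 → 0 °C.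
  - Epoxidation of the C2=C3 enol-ether bond should give the 2,3-epoxide of 8 F1. Methanol opens it at the oxocarbenium-stabilised C2 to the 2-methoxy-2,3-dihydrobenzofuran-3-ol F2.
  - O-Methylation (NaH, MeI, THF, 0 °C) should give the 5-bromo-2,3-dimethoxy adduct F3.
  - PPTS in toluene removes methanol to give the 5-bromo-3-methoxybenzofuran F4.
  - Bromine–lithium exchange as in step 6 gives the C5 aryllithium F5, which prenyl bromide 9 alkylates to 14. Compound 14 is then deprotected as in step 8.

Step 8.
- What may go wrong:
  - The freed C6 phenol may add to the prenyl alkene under acid catalysis (chroman ring closure).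
  - The C3 enol ether may be cleaved.
  - Ionisation at C3 may compete and trigger a 1,2-aryl shift.
- Fallback (staged sequence with a protecting-group exchange, so that no free phenol meets Brønsted acid), from 13 back to 15:
  - PPTS (cat.) in toluene at rt should effect only the loss of methanol, and 14 is isolated.
  - TESOTf and 2,2'-bipyridyl in CH2Cl2 (0 °C → rt) convert the aryl MOM ethers directly into the bis(triethylsilyl) ether of the target F6.
  - TBAF buffered with AcOH in THF at 0 °C releases 15.

Step 6.
- What may go wrong:
  - The aryl anion may be protonated, or it may migrate to the more acidic C7 position.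
  - Attack may occur at the tertiary terminus of the allyl system.
  - Halogen exchange with prenyl bromide may lead to homocoupling.
- Fallback (cross-coupling plus metathesis in place of organolithium alkylation), from 8 back to 11:
  - Stille coupling of 8 with allyltributylstannane (Pd(PPh3)4, DMF, 100 °C) should give the 5-allylbenzofuran F7.
  - Cross metathesis with excess 2-methylbut-2-ene (second-generation Grubbs catalyst, CH2Cl2, 40 °C) converts the allyl group into the prenyl group of 11.

**Further compounds**
F1 | step 7 | 2,3-epoxide of 8 (5-bromo-2,3-epoxy-2-[4-methoxy-3-(methoxymethoxy)phenyl]-6-(methoxymethoxy)-2,3-dihydro-1-benzofuran, racemic, not isolated) | COCOc1cc2OC3(c4ccc(OC)c(OCOC)c4)OC3c2cc1Br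
F2 | step 7 | 5-bromo-2-methoxy-2-[4-methoxy-3-(methoxymethoxy)phenyl]-6-(methoxymethoxy)-2,3-dihydro-1-benzofuran-3-ol (racemic, configuration undefined) | COCOc1cc2OC(OC)(c3ccc(OC)c(OCOC)c3)C(O)c2cc1Br
F3 | step 7 | 5-bromo-2,3-dimethoxy-2-[4-methoxy-3-(methoxymethoxy)phenyl]-6-(methoxymethoxy)-2,3-dihydro-1-benzofuran (racemic, configuration undefined) | COCOc1cc2OC(OC)(c3ccc(OC)c(OCOC)c3)C(OC)c2cc1Br
F4 | step 7 | 5-bromo-3-methoxy-2-[4-methoxy-3-(methoxymethoxy)phenyl]-6-(methoxymethoxy)-1-benzofuran | COCOc1cc2oc(-c3ccc(OC)c(OCOC)c3)c(OC)c2cc1Br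
F5 | step 7 | {3-methoxy-2-[4-methoxy-3-(methoxymethoxy)phenyl]-6-(methoxymethoxy)-1-benzofuran-5-yl}lithium (not isolated) | COCOc1cc2oc(-c3ccc(OC)c(OCOC)c3)c(OC)c2cc1[Li]
F6 | step 8 | bis(triethylsilyl) ether of 15 | COc1ccc(-c2oc3cc(O[Si](CC)(CC)CC)c(CC=C(C)C)cc3c2OC)cc1O[Si](CC)(CC)CC
F7 | step 6 | 2-[4-methoxy-3-(methoxymethoxy)phenyl]-6-(methoxymethoxy)-5-(prop-2-en-1-yl)-1-benzofuran | COCOc1cc2oc(-c3ccc(OC)c(OCOC)c3)cc2cc1CC=C
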